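The cyclopentane (C1, C2, C3, C4, C5, daucane numbering; C1 is the ring-fusion carbon bearing the methyl, C4 the carbinol carbon bearing the isopropyl, C5 the ring-fusion CH) is opened at C1–C5 and C3–C4; the cycloheptene is C1, C5 and C6–C10. A quaternary C1 beside C5–H, with oxygen on C4, is the imprint of a Claisen rearrangement followed by alkene hydroacylation. An acyclic allyl vinyl ether, in which C3 and C4 are linked only through oxygen, rearranges to a pent-4-enal (C1–C5 and both stereocentres), which a rhodium catalyst closes in the same pot to the cyclopentanone (C3–C4). That oxygen becomes the C4 hydroxyl; metathesis closes the cycloheptene later.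

Key step: step 8

Remark: in steps 2 and 4 the antipode of the chiral ligand or acid is taken that delivers the configuration drawn.

Step 1
Reactants: 1 but-2-yn-1-ol
Product: 2 (2Z)-3-iodobut-2-en-1-ol
Conditions: NaAlH2(OCH2CH2OCH3)2, THF, 0 → 25 °C; then I2, −78 → 0 °C
Reagents that add atoms: iodine, [I][I]
Why: Hydroxyl-directed trans-hydroalumination of the propargylic alcohol places aluminium on C3 cis to the CH2O group, and iodinolysis with retention should give the (Z)-vinyl iodide.

Step 2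
Reactants: 2 (2Z)-3-iodobut-2-en-1-ol; 3 acrolein
Product: 4 (2Z,4R)-3-methylhexa-2,5-diene-1,4-diol
Conditions: CrCl2 (3.5 equiv), NiCl2 (2 mol %), (S)-N-[2-(4-isopropyl-4,5-dihydrooxazol-2-yl)-6-methylphenyl]methanesulfonamide (3.8 equiv), Et3N, THF, 25 °C
Reagents that add atoms: none
Why: Nozaki–Hiyama–Kishi alkenylation, in which the alkenyl species of trivalent chromium keeps the Z geometry and adds 1,2 to acrolein, the chiral oxazoline–sulfonamide ligand on chromium selecting the aldehyde face that gives the (R)-carbinol (the later C10).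

Step 3
Reactants: 4 (2Z,4R)-3-methylhexa-2,5-diene-1,4-diol
Product: 6 (2Z,4R)-4-[(tert-butyldimethylsilyl)oxy]-3-methylhexa-2,5-dien-1-ol, via bis-silyl ether 5 (not isolated)
Conditions: TBSOTf (2.4 equiv), 2,6-lutidine, CH2Cl2, −78 → 0 °C; then THF, pyridine, HF·pyridine, 0 °C
Reagents that add atoms: tert-butyldimethylsilyl trifluoromethanesulfonate, CC(C)(C)[Si](C)(C)OS(=O)(=O)C(F)(F)F
Why: Exhaustive silylation followed in the same flask by buffered fluoride cleavage of the unhindered primary allylic silyl ether should leave the hindered secondary ether in place (selective protection/deprotection).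

Step 4
Reactants: 7 3-(trimethylsilyl)prop-2-ynal; 8 4,4,5,5-tetramethyl-2-(2-methylprop-2-en-1-yl)-1,3,2-dioxaborolane
Product: 10 (3R)-5-methylhex-5-en-1-yn-3-ol, via borate ester 9 (not isolated)
Conditions: (R)-3,3′-bis(2,4,6-triisopropylphenyl)-1,1′-binaphthyl-2,2′-diyl hydrogen phosphate (5 mol %), toluene, −30 °C; then K2CO3, MeOH, 25 °C
Reagents that add atoms: none
Why: Chiral phosphoric acid-catalysed allylboration through a closed six-membered transition state transfers the 2-methylallyl group to one aldehyde face and sets the (R)-carbinol (the later C6), and basic methanolysis then cleaves the borate and the alkynyl C–Si bond.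

Step 5
Reactants: 10 (3R)-5-methylhex-5-en-1-yn-3-ol
Product: 11 (3R)-5-methyl-3-[(triethylsilyl)oxy]hex-5-en-1-yne
Conditions: TESCl, imidazole, CH2Cl2, 0 °C
Reagents that add atoms: chlorotriethylsilane, CC[Si](Cl)(CC)CC
Why: Standard silylation of a secondary alcohol with a chlorosilane and imidazole.

Step 6
Reactants: 11 (3R)-5-methyl-3-[(triethylsilyl)oxy]hex-5-en-1-yne
Product: 12 (1E,3R)-1-iodo-5-methyl-3-[(triethylsilyl)oxy]hexa-1,5-diene
Conditions: Cp2Zr(H)Cl, THF, 25 °C; then I2, 0 °C
Reagents that add atoms: iodine, [I][I]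
Why: Hydrozirconation of the terminal alkyne is syn and places zirconium on the terminal carbon, iodinolysis with retention gives the (E)-vinyl iodide, and the 1,1-disubstituted alkene reacts far more slowly.

Step 7
Reactants: 6 (2Z,4R)-4-[(tert-butyldimethylsilyl)oxy]-3-methylhexa-2,5-dien-1-ol; 12 (1E,3R)-1-iodo-5-methyl-3-[(triethylsilyl)oxy]hexa-1,5-diene
Product: 13 tert-butyldimethylsilyl ether of (3R,4Z)-4-methyl-6-{[(1E,3R)-5-methyl-3-[(triethylsilyl)oxy]hexa-1,5-dien-1-yl]oxy}hexa-1,4-dien-3-ol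
Conditions: copper iodide CuI (10 mol %), 3,4,7,8-tetramethyl-1,10-phenanthroline (20 mol %), Cs2CO3, toluene, 80 °C
Reagents that add atoms: none
Why: Copper-catalysed Ullmann-type C–O coupling of a vinyl iodide with a primary allylic alcohol proceeds with retention of the vinyl geometry, and 80 °C should stay below the temperature at which this allyl vinyl ether rearranges.

Step 8
Reactants: 13 the allyl vinyl ether
Product: 15 (2S,3R)-3-[(1R)-1-[(tert-butyldimethylsilyl)oxy]prop-2-en-1-yl]-3-methyl-2-[(1R)-3-methyl-1-[(triethylsilyl)oxy]but-3-en-1-yl]cyclopentan-1-one, via pentenal 14 (not isolated)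
Conditions: PhCl (0.02 M), 135 °C, sealed tube; then 60 °C, [Rh(dppe)(acetone)2]BF4 (10 mol %)
Reagents that add atoms: none
Why: Heating triggers a chair-like [3,3] sigmatropic (Claisen) shift that forms C1–C5 and unmasks pent-4-enal 14; the cationic catalyst of monovalent rhodium then adds oxidatively into the formyl C–H bond, the vinyl group inserts into Rh–H with rhodium on the terminal carbon to give a six-membered acyl rhodacycle, and reductive elimination forms C3–C4. The closest known reaction type is the tandem Claisen rearrangement/intramolecular hydroacylation of allyl vinyl ethers to cyclopentanones. Only the cyclopentanone ring is closed here, in the endo sense typical of pent-4-enal hydroacylation (acyl carbon to the terminal alkene carbon, formally 5-endo-trig), whereas C1–C5 is formed without ring closure. C1 is controlled by the C10 stereocentre, because in the (Z)-allyl unit A(1,3) strain holds the C10–H bond in the alkene plane and the enol ether carbon should add to the face anti to the C10–O bond; C5 follows from the chair geometry, in which the (E)-enol ether substituent and the C1 methyl are both equatorial, so that H-5 and the methyl end up cis on the ring. The step needs the acyl rhodium hydride to engage only the vinyl group on C1, which is secured because only this alkene makes a pent-4-enal (the two others would require a slower hex-5-enal closure), and it needs C5 to keep its configuration, which the neutral, base-free medium secures.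

Step 9
Reactants: 15 the cyclopentanone
Product: 16 (4R,5S)-4-[(1R)-1-[(tert-butyldimethylsilyl)oxy]prop-2-en-1-yl]-4-methyl-5-[(1R)-3-methyl-1-[(triethylsilyl)oxy]but-3-en-1-yl]cyclopent-1-en-1-yl trifluoromethanesulfonate
Conditions: KHMDS, THF, −78 °C; then PhNTf2, −78 → 0 °C
Reagents that add atoms: N-phenylbis(trifluoromethanesulfonimide), O=S(=O)(N(c1ccccc1)S(=O)(=O)C(F)(F)F)C(F)(F)F
Why: Kinetic deprotonation by the bulky amide should occur at the unhindered C3 methylene and not at the congested C5 methine, and O-triflation of the enolate fixes the C3=C4 enol triflate without touching C5.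

Step 10
Reactants: 16 the enol triflate; 17 isopropylmagnesium chloride
Product: 18 (4R,5S)-4-[(1R)-1-[(tert-butyldimethylsilyl)oxy]prop-2-en-1-yl]-4-methyl-5-[(1R)-3-methyl-1-[(triethylsilyl)oxy]but-3-en-1-yl]-1-(propan-2-yl)cyclopent-1-ene
Conditions: Fe(acac)3 (5 mol %), THF/NMP, −30 °C
Reagents that add atoms: none
Why: Iron-catalysed Kumada-type cross-coupling of alkenyl triflates with alkyl Grignard reagents is fast at low temperature and tolerates silyl ethers and isolated alkenes.

Step 11
Reactants: 18 the isopropylcyclopentene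
Product: 19 (1S,2S,3R,5R)-3-[(1R)-1-[(tert-butyldimethylsilyl)oxy]prop-2-en-1-yl]-3-methyl-2-[(1R)-3-methyl-1-[(triethylsilyl)oxy]but-3-en-1-yl]-1-(propan-2-yl)-6-oxabicyclo[3.1.0]hexane
Conditions: mCPBA (1.05 equiv), NaHCO3, CH2Cl2, −20 °C
Reagents that add atoms: 3-chloroperoxybenzoic acid, OOC(=O)c1cccc(Cl)c1
Why: Prilezhaev epoxidation, in which the trisubstituted C3=C4 cyclopentene is the most electron-rich of the three alkenes and the peracid should approach anti to the allylic C5 side chain, on the face of H-5 and the C1 methyl, which puts the oxygen on C4 in the configuration of the target.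

Step 12
Reactants: 19 the epoxide
Product: 21 (1S,2S,3R)-3-[(1R)-1-[(tert-butyldimethylsilyl)oxy]prop-2-en-1-yl]-2-[(1R)-1-hydroxy-3-methylbut-3-en-1-yl]-3-methyl-1-(propan-2-yl)cyclopentan-1-ol, via triethylsilyl ether 20 (not isolated)
Conditions: LiAlH4, THF, 0 → 50 °C; work-up with 1 M aqueous HCl/THF, 25 °C
Reagents that add atoms: none
Why: Hydride opens the trisubstituted epoxide by SN2 attack at the secondary carbon C3, so the C4–O bond and the tertiary carbinol configuration stay intact, and the dilute acid work-up should cleave the triethylsilyl ether but not the more robust tert-butyldimethylsilyl ether.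

Step 13
Reactants: 21 the diene diol
Product: 22 (3S,3aS,4R,8R,8aR)-8-[(tert-butyldimethylsilyl)oxy]-6,8a-dimethyl-3-(propan-2-yl)-1,2,3,3a,4,5,8,8a-octahydroazulene-3,4-diol
Conditions: second-generation Grubbs catalyst RuCl2(=CHPh)(PCy3)(H2IMes) (10 mol %), toluene (0.005 M), 80 °C
Reagents that add atoms: none
Why: Ring-closing metathesis between the 1,1-disubstituted and the monosubstituted alkene, held cis on the cyclopentane, should close the cycloheptene and form the trisubstituted C8=C9 bond with loss of ethene.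

Step 14
Reactants: 22 the bicyclic diol; 23 4-acetoxybenzoyl chloride
Product: 24 (3S,3aS,4R,8R,8aR)-8-[(tert-butyldimethylsilyl)oxy]-3-hydroxy-6,8a-dimethyl-3-(propan-2-yl)-1,2,3,3a,4,5,8,8a-octahydroazulen-4-yl 4-(acetyloxy)benzoate
Conditions: pyridine, DMAP (cat.), CH2Cl2, 0 → 25 °C
Reagents that add atoms: none
Why: DMAP-catalysed acylation distinguishes the secondary C6 hydroxyl from the unreactive tertiary C4 hydroxyl.

Step 15
Reactants: 24 the silyl ether benzoate
Product: 25 (3S,3aS,4R,8R,8aR)-3,8-dihydroxy-6,8a-dimethyl-3-(propan-2-yl)-1,2,3,3a,4,5,8,8a-octahydroazulen-4-yl 4-(acetyloxy)benzoate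
Conditions: HF·pyridine, pyridine, THF, 0 → 25 °C
Reagents that add atoms: none
Why: Fluoride cleaves the C10 silyl ether, while the benzoate and the aryl acetate are stable to buffered HF·pyridine.

Step 16
Reactants: 25 the C10 alcohol; 26 3-methylbutanoic anhydride
Product: 27 (3S,3aS,4R,8R,8aR)-3-hydroxy-6,8a-dimethyl-8-[(3-methylbutanoyl)oxy]-3-(propan-2-yl)-1,2,3,3a,4,5,8,8a-octahydroazulen-4-yl 4-(acetyloxy)benzoate
Conditions: Et3N, DMAP, CH2Cl2, 25 °C
Reagents that add atoms: none
Why: DMAP-catalysed acyl transfer esterifies the secondary allylic C10 hydroxyl, and the tertiary C4 hydroxyl does not react.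

Step 17
Reactants: 27 the aryl acetate
Product: 28 (3S,3aS,4R,8R,8aR)-3-hydroxy-6,8a-dimethyl-8-[(3-methylbutanoyl)oxy]-3-(propan-2-yl)-1,2,3,3a,4,5,8,8a-octahydroazulen-4-yl 4-hydroxybenzoate
Conditions: K2CO3 (0.3 equiv), MeOH, 0 °C
Reagents that add atoms: none
Why: Aryl acetates undergo base-catalysed methanolysis far faster than alkyl esters and benzoates, and the phenoxide formed deactivates the benzoate towards transesterification.

Compound list
1 | but-2-yn-1-ol | CC#CCO | starting material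
2 | (2Z)-3-iodobut-2-en-1-ol | C/C(I)=C/CO | intermediate
3 | acrolein (prop-2-enal) | C=CC=O | starting material
4 | (2Z,4R)-3-methylhexa-2,5-diene-1,4-diol | C=C[C@@H](O)/C(C)=C\CO | intermediate
5 | (3R,4Z)-3,6-bis[(tert-butyldimethylsilyl)oxy]-4-methylhexa-1,4-diene | C=C[C@@H](O[Si](C)(C)C(C)(C)C)/C(C)=C\CO[Si](C)(C)C(C)(C)C | intermediate
6 | (2Z,4R)-4-[(tert-butyldimethylsilyl)oxy]-3-methylhexa-2,5-dien-1-ol | C=C[C@@H](O[Si](C)(C)C(C)(C)C)/C(C)=C\CO | intermediate
7 | 3-(trimethylsilyl)prop-2-ynal | C[Si](C)(C)C#CC=O | starting material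
8 | 4,4,5,5-tetramethyl-2-(2-methylprop-2-en-1-yl)-1,3,2-dioxaborolane | CC(=C)CB1OC(C)(C)C(C)(C)O1 | starting material
9 | 2-{[(3R)-5-methyl-1-(trimethylsilyl)hex-5-en-1-yn-3-yl]oxy}-4,4,5,5-tetramethyl-1,3,2-dioxaborolane | C[Si](C)(C)C#C[C@H](OB1OC(C)(C)C(C)(C)O1)CC(C)=C | intermediate
10 | (3R)-5-methylhex-5-en-1-yn-3-ol | C#C[C@H](O)CC(C)=C | intermediate
11 | (3R)-5-methyl-3-[(triethylsilyl)oxy]hex-5-en-1-yne | C#C[C@H](O[Si](CC)(CC)CC)CC(C)=C | intermediate
12 | (1E,3R)-1-iodo-5-methyl-3-[(triethylsilyl)oxy]hexa-1,5-diene | I/C=C/[C@H](O[Si](CC)(CC)CC)CC(C)=C | intermediate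
13 | tert-butyldimethylsilyl ether of (3R,4Z)-4-methyl-6-{[(1E,3R)-5-methyl-3-[(triethylsilyl)oxy]hexa-1,5-dien-1-yl]oxy}hexa-1,4-dien-3-ol | C=C[C@@H](O[Si](C)(C)C(C)(C)C)/C(C)=C\CO/C=C/[C@H](O[Si](CC)(CC)CC)CC(C)=C | intermediate
14 | (2S,3R,4R)-4-[(tert-butyldimethylsilyl)oxy]-3-ethenyl-3-methyl-2-[(1R)-3-methyl-1-[(triethylsilyl)oxy]but-3-en-1-yl]hex-5-enal | C=C[C@@H](O[Si](C)(C)C(C)(C)C)[C@](C)(C=C)[C@H](C=O)[C@H](O[Si](CC)(CC)CC)CC(C)=C | intermediate
15 | (2S,3R)-3-[(1R)-1-[(tert-butyldimethylsilyl)oxy]prop-2-en-1-yl]-3-methyl-2-[(1R)-3-methyl-1-[(triethylsilyl)oxy]but-3-en-1-yl]cyclopentan-1-one | C=C[C@@H](O[Si](C)(C)C(C)(C)C)[C@]1(C)CCC(=O)[C@@H]1[C@H](O[Si](CC)(CC)CC)CC(C)=C | intermediate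
16 | (4R,5S)-4-[(1R)-1-[(tert-butyldimethylsilyl)oxy]prop-2-en-1-yl]-4-methyl-5-[(1R)-3-methyl-1-[(triethylsilyl)oxy]but-3-en-1-yl]cyclopent-1-en-1-yl trifluoromethanesulfonate | C=C[C@@H](O[Si](C)(C)C(C)(C)C)[C@]1(C)CC=C(OS(=O)(=O)C(F)(F)F)[C@@H]1[C@H](O[Si](CC)(CC)CC)CC(C)=C | intermediate
17 | isopropylmagnesium chloride | CC(C)[Mg]Cl | starting material
18 | (4R,5S)-4-[(1R)-1-[(tert-butyldimethylsilyl)oxy]prop-2-en-1-yl]-4-methyl-5-[(1R)-3-methyl-1-[(triethylsilyl)oxy]but-3-en-1-yl]-1-(propan-2-yl)cyclopent-1-ene | C=C[C@@H](O[Si](C)(C)C(C)(C)C)[C@]1(C)CC=C(C(C)C)[C@@H]1[C@H](O[Si](CC)(CC)CC)CC(C)=C | intermediate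
19 | (1S,2S,3R,5R)-3-[(1R)-1-[(tert-butyldimethylsilyl)oxy]prop-2-en-1-yl]-3-methyl-2-[(1R)-3-methyl-1-[(triethylsilyl)oxy]but-3-en-1-yl]-1-(propan-2-yl)-6-oxabicyclo[3.1.0]hexane | C=C[C@@H](O[Si](C)(C)C(C)(C)C)[C@]2(C)C[C@H]3O[C@@]3(C(C)C)[C@@H]2[C@H](O[Si](CC)(CC)CC)CC(C)=C | intermediate
20 | (1S,2S,3R)-3-[(1R)-1-[(tert-butyldimethylsilyl)oxy]prop-2-en-1-yl]-3-methyl-2-[(1R)-3-methyl-1-[(triethylsilyl)oxy]but-3-en-1-yl]-1-(propan-2-yl)cyclopentan-1-ol | C=C[C@@H](O[Si](C)(C)C(C)(C)C)[C@]1(C)CC[C@](O)(C(C)C)[C@@H]1[C@H](O[Si](CC)(CC)CC)CC(C)=C | intermediate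
21 | (1S,2S,3R)-3-[(1R)-1-[(tert-butyldimethylsilyl)oxy]prop-2-en-1-yl]-2-[(1R)-1-hydroxy-3-methylbut-3-en-1-yl]-3-methyl-1-(propan-2-yl)cyclopentan-1-ol | C=C[C@@H](O[Si](C)(C)C(C)(C)C)[C@]1(C)CC[C@](O)(C(C)C)[C@@H]1[C@H](O)CC(C)=C | intermediate
22 | (3S,3aS,4R,8R,8aR)-8-[(tert-butyldimethylsilyl)oxy]-6,8a-dimethyl-3-(propan-2-yl)-1,2,3,3a,4,5,8,8a-octahydroazulene-3,4-diol | CC1=C[C@@H](O[Si](C)(C)C(C)(C)C)[C@]2(C)CC[C@](O)(C(C)C)[C@@H]2[C@H](O)C1 | intermediate
23 | 4-acetoxybenzoyl chloride | CC(=O)Oc1ccc(cc1)C(Cl)=O | starting material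
24 | (3S,3aS,4R,8R,8aR)-8-[(tert-butyldimethylsilyl)oxy]-3-hydroxy-6,8a-dimethyl-3-(propan-2-yl)-1,2,3,3a,4,5,8,8a-octahydroazulen-4-yl 4-(acetyloxy)benzoate | CC1=C[C@@H](O[Si](C)(C)C(C)(C)C)[C@]2(C)CC[C@](O)(C(C)C)[C@@H]2[C@H](OC(=O)c2ccc(OC(C)=O)cc2)C1 | intermediate
25 | (3S,3aS,4R,8R,8aR)-3,8-dihydroxy-6,8a-dimethyl-3-(propan-2-yl)-1,2,3,3a,4,5,8,8a-octahydroazulen-4-yl 4-(acetyloxy)benzoate | CC1=C[C@@H](O)[C@]2(C)CC[C@](O)(C(C)C)[C@@H]2[C@H](OC(=O)c2ccc(OC(C)=O)cc2)C1 | intermediate
26 | 3-methylbutanoic anhydride | CC(C)CC(=O)OC(=O)CC(C)C | starting material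
27 | (3S,3aS,4R,8R,8aR)-3-hydroxy-6,8a-dimethyl-8-[(3-methylbutanoyl)oxy]-3-(propan-2-yl)-1,2,3,3a,4,5,8,8a-octahydroazulen-4-yl 4-(acetyloxy)benzoate | CC1=C[C@@H](OC(=O)CC(C)C)[C@]2(C)CC[C@](O)(C(C)C)[C@@H]2[C@H](OC(=O)c2ccc(OC(C)=O)cc2)C1 | intermediate
28 | (3S,3aS,4R,8R,8aR)-3-hydroxy-6,8a-dimethyl-8-[(3-methylbutanoyl)oxy]-3-(propan-2-yl)-1,2,3,3a,4,5,8,8a-octahydroazulen-4-yl 4-hydroxybenzoate | CC1=C[C@@H](OC(=O)CC(C)C)[C@]2(C)CC[C@](O)(C(C)C)[C@@H]2[C@H](OC(=O)c2ccc(O)cc2)C1 | target

Total step count: 17. Longest linear sequence: 14 steps (steps 1–3 and 7–17; the branch through steps 4–6 is equally long).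

Steps most likely to fail

Step 8. In the rhodium stage, loss of CO from the acyl rhodium hydride (decarbonylation) and hydride-induced migration of the two spectator terminal alkenes can outrun ring closure at the neopentyl vinyl group. In the thermal stage, a boat transition state or weak facial control by C10 would erode the C1/C5 relationship. The fallback sets out from 13 and comes back at 15. Compound 13 is rearranged thermally alone (toluene, 135 °C) and aldehyde 14 is isolated. Condensation with 2-amino-3-methylpyridine (molecular sieves, toluene) gives the N-(3-methylpyridin-2-yl) aldimine F1. RhCl(PPh3)3 (monovalent rhodium, toluene, 110 °C) then effects pyridine-directed activation of the imine C–H bond and intramolecular insertion of the vinyl group to give the cyclic ketimine F2; decarbonylation is not possible on this path. Hydrolysis with aqueous acetic acid should return ketone 15.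

Step 2. Enantiofacial discrimination may be poor in the addition of the alkenylchromium species to the small, unhindered acrolein, and the free hydroxyl may disturb the chromium–ligand complex. The fallback sets out from 2 and comes back at 5. A ligand-free Nozaki–Hiyama–Kishi reaction of 2 with acrolein (CrCl2, NiCl2 cat., DMF) gives the racemic diol F3. TBSCl and imidazole silylate the primary hydroxyl to give the racemic mono-silyl ether F4. Lipase-catalysed transesterification with vinyl acetate (lipase from Burkholderia cepacia, hexane) should acylate the (R)-alcohol to the (R)-acetate F5, which is separated from the unreacted (S)-alcohol. Methanolysis (K2CO3, MeOH) gives the (R)-alcohol F6, and TBSOTf/2,6-lutidine converts it into 5, which is then isolated and taken to 6 by the fluoride stage of step 3.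

Step 7. Compound 13 may rearrange prematurely at the coupling temperature, and the aldehyde so formed would suffer base-induced epimerisation at C5 or β-elimination of the silyloxy group under carbonate. The fallback sets out from 11 (with 6 as partner) and comes back at 13. Hydroboration of alkyne 11 with pinacolborane, catalysed by Cp2Zr(H)Cl (Et3N, 60 °C), gives the (E)-alkenylboronate F7. Oxidative coupling of F7 with alcohol 6, promoted by Cu(OAc)2 (divalent copper) and Et3N in CH2Cl2 under air at 25 °C, should form the enol ether C–O bond with retention of geometry, far below the rearrangement temperature, and give 13.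

Further compounds
F1 | step 8 | N-(3-methylpyridin-2-yl) aldimine of aldehyde 14 | C=C[C@@H](O[Si](C)(C)C(C)(C)C)[C@](C)(C=C)[C@H](/C=N/c1ncccc1C)[C@H](O[Si](CC)(CC)CC)CC(C)=C
F2 | step 8 | N-(3-methylpyridin-2-yl) ketimine of cyclopentanone 15 (imine geometry not defined) | C=C[C@@H](O[Si](C)(C)C(C)(C)C)[C@]1(C)CCC(=Nc2ncccc2C)[C@@H]1[C@H](O[Si](CC)(CC)CC)CC(C)=C
F3 | step 2 | racemic (2Z)-3-methylhexa-2,5-diene-1,4-diol | C=CC(O)/C(C)=C\CO
F4 | step 2 | racemic (4Z)-6-[(tert-butyldimethylsilyl)oxy]-4-methylhexa-1,4-dien-3-ol | C=CC(O)/C(C)=C\CO[Si](C)(C)C(C)(C)C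
F5 | step 2 | (3R,4Z)-6-[(tert-butyldimethylsilyl)oxy]-4-methylhexa-1,4-dien-3-yl acetate | C=C[C@@H](OC(C)=O)/C(C)=C\CO[Si](C)(C)C(C)(C)C
F6 | step 2 | (3R,4Z)-6-[(tert-butyldimethylsilyl)oxy]-4-methylhexa-1,4-dien-3-ol | C=C[C@@H](O)/C(C)=C\CO[Si](C)(C)C(C)(C)C
F7 | step 7 | 2-[(1E,3R)-5-methyl-3-[(triethylsilyl)oxy]hexa-1,5-dien-1-yl]-4,4,5,5-tetramethyl-1,3,2-dioxaborolane | CC1(C)OB(/C=C/[C@H](O[Si](CC)(CC)CC)CC(C)=C)OC1(C)C
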